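Time first: the next flask is to stand 15 h, and you must choose between [free catalyst] = 0.32 mM and oak's 0.48 mM.

| flask | substrate | gas phase | free catalyst | remark | time |
|---|---|---|---|---|---|
| maple | 0.050 M | 15 mM (held) | 0.21 mM | run made earlier |  |
| oak | 0.050 M | 15 mM (held) | 0.48 mM | run made earlier |  |
| flask | 0.050 M | 15 mM (held) | 0.32 mM |  | 15 h |

- maple (time / h: product / %, substrate / %): 0.500: 1.6, 98.9; 1.33: 4.3, 94.7; 2.50: 10.4, 89.5; 4.00: 16.6, 83.1; 5.00: 20.2, 78.9; 8.00: 30.8, 70.0; 10.0: 36.0, 64.6
- oak (time / h: product / %, substrate / %): 0.667: 2.3, 97.5; 1.00: 4.2, 95.2; 1.50: 6.8, 92.4; 2.50: 12.4, 87.8; 4.00: 19.2, 80.0; 6.00: 27.0, 71.2; 10.0: 40.8, 59.0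

(standard deviation of a reading: 0.5 percentage points)

- at the start none of the gas phase is in solution

- product at 15 h, in percent of the substrate charged
- concentration of dissolved gas in solution at 15 h, in percent of saturation

Work with what is left, not with what is made. The apparent first-order constant is minus the logarithm of [substrate] over its charged value, divided by the time. At the last readings, at 10.0 h, it reads 0.0437 /h in maple and 0.0528 /h in oak. But maple read 0.0474 /h at 5.00 h, so the reading sags with time, and my fraction left will lean low.

Both runs share the new flask's substrate charge, 0.050 M, and differ in catalyst. A catalyst factor of 2.29 moves the constant by 1.21, a power of 0.228. At 0.32 mM I therefore take a loss constant of 0.0481 /h, which is a half-life of 14.4 h. After 15 h that leaves 48.6% of the substrate, and since the two columns sum to about the charge, 51.4% is product. Oak's constant leaves 45.3%, which is 3.3 percentage points less, so by this reckoning 1.50 times the catalyst buys that much more product. You weigh that gain against the catalyst; the flask reckoned here stays at 0.32 mM. The readings show no dissolved gas, so I commit to no figure for it.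

The forecast, holding that “the catalyst is nearly saturating”, gives 52% of product and 98% of saturation.

The flask gives 49.1% of product and dissolved gas at 44.4% of saturation, under this scheme:

    gas phase ⇌ dissolved gas, rate k1*(csat - [dissolved gas]) (kL = 6.96 × 10⁻⁵ /s)
    dissolved gas → decomposed reagent (k = 4.41 × 10⁻⁵ /s)
    2 free catalyst → spent catalyst B (k = 0.154 /M/s)
    dissolved gas + free catalyst → spent catalyst A (k = 0.00341 /M/s)
    substrate + dissolved gas + free catalyst → free catalyst + product (k = 42.9 /M²/s)

At 15.0 h the flask makes dissolved gas 1.14 times as fast as it uses it up, each step taken net. A neighbour charged with 0.12 M of substrate, all else held, keeps 68% where 0.0481 /h reckons 48.6%. Its own constant is 0.0261 /h, about half of 0.0481 /h.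

The runs were generated by integration for an exercise; scatter was added.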